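**Strategy.** Labdane numbering is used. Ring A (C1–C5, C10) is cut across C2–C3 and C5–C10 into two C5 units: enal 6 (C1, C2, C10, C20, masked C9) and phosphonate 7 (C3–C6, C18). One operation joins them: Horner–Wadsworth–Emmons olefination makes C2=C3, and the resulting hexatriene, whose termini are C5 and C10, closes by thermal 6π-electrocyclisation, creating the quaternary C10. The step exploits that C5 and C10 each carry one carbon of ring B (C6 as nitrile, C9 as chiral acetal), so ring B follows by a Stetter reaction; the second C4 methyl is added later by cuprate addition, and C9 is oxygenated from the α-face.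

Key step: step 3

Remark: comments use labdane numbering (ring A = C1–C5, C10; ring B = C5–C10; side chain C11–C16; C17 on C8, C18/C19 on C4, C20 on C10); the (R,R)-acetal is protecting group and resolving handle, since the two C10 configurations formed in step 3 are diastereomers and are separated there; 4, 7, 12 and 23 are taken as purchasable.

Step 1
Reactants: 1 1,1-dimethoxypropan-2-one; 2 (1R,2R)-1,2-diphenylethane-1,2-diol
Product: 3 1-[(4R,5R)-4,5-diphenyl-1,3-dioxolan-2-yl]ethan-1-one
Conditions: TsOH·H2O (cat.), toluene, 90 °C, MeOH distilled off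
Reagents that add atoms: none
Why: Acid-catalysed transacetalisation driven by removal of methanol exchanges the dimethyl acetal for the dioxolane; the two (R)-centres of the diol are not touched and later make the C10 epimers diastereomeric.

Step 2
Reactants: 3 1-[(4R,5R)-4,5-diphenyl-1,3-dioxolan-2-yl]ethan-1-one; 4 diethyl [(E)-2-(cyclohexylamino)ethenyl]phosphonate
Product: 6 (2E)-3-[(4R,5R)-4,5-diphenyl-1,3-dioxolan-2-yl]but-2-enal, via N-cyclohexyl enimine 5 (not isolated)
Conditions: NaH, THF, 0 °C → rt; then aq. oxalic acid, toluene, rt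
Reagents that add atoms: water, O
Why: Nagata formyl-olefination, a Horner–Wadsworth–Emmons reaction of the metallated enamine phosphonate with the activated α,α-dialkoxy ketone followed by mild hydrolysis of the enimine, adds C1 and C2 as an enal; no stereocentre is formed and the E/Z ratio is irrelevant because this double bond ends as the sp3 pair C1–C10.

Step 3
Reactants: 6 (2E)-3-[(4R,5R)-4,5-diphenyl-1,3-dioxolan-2-yl]but-2-enal; 7 diethyl [(2E)-3-cyano-2-methylprop-2-en-1-yl]phosphonate
Product: 10 (6S)-2,6-dimethyl-6-[(4R,5R)-4,5-diphenyl-1,3-dioxolan-2-yl]cyclohexa-1,3-diene-1-carbonitrile, via triene nitrile 8 (not isolated), via cyclohexa-2,4-diene nitrile 9 (not isolated)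
Conditions: NaH, THF, 0 °C → rt; then I2 (5 mol %), o-xylene, 150 °C (sealed); then DBU (cat.), rt; separation of the C6 epimers
Reagents that add atoms: none
Why: The anion of 7 adds to the aldehyde of 6 and loses diethyl phosphate (vinylogous Horner–Wadsworth–Emmons olefination), which forms C2=C3 and gives triene 8; iodine equilibrates the double bonds, the (4Z)-isomer undergoes thermal disrotatory 6π-electrocyclisation (C5–C10) to 9, and a [1,5]-hydrogen shift, completed by DBU, moves the diene into conjugation with the nitrile to give 10. The closest known reaction type is the olefination/6π-electrocyclisation sequence that converts C5 phosphonates and enals into safranate-type cyclohexadienes. Ring A is closed in the hexatriene-to-cyclohexa-1,3-diene (6π, disrotatory) mode; no other ring is formed. The quaternary centre C10 (C6 of 10) is the only stereocentre kept: it forms without reliable facial bias, the (4R,5R)-dioxolane makes its two configurations diastereomers, and the (6S)-isomer is separated here by chromatography or crystallisation, while C5 is planarised on purpose and set in step 7. The step needs cross-selectivity in the olefination, secured by adding 6 to the preformed stabilised phosphonate anion, and a Z central double bond, secured because the iodine-mediated equilibrium is drained only through the irreversible ring closure of that isomer.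

Step 4
Reactants: 10 (6S)-2,6-dimethyl-6-[(4R,5R)-4,5-diphenyl-1,3-dioxolan-2-yl]cyclohexa-1,3-diene-1-carbonitrile
Product: 11 (6S)-2,6-dimethyl-6-[(4R,5R)-4,5-diphenyl-1,3-dioxolan-2-yl]cyclohex-1-ene-1-carbonitrile
Conditions: H2 (1 atm), RhCl(PPh3)3 (5 mol %), toluene–EtOH, rt
Reagents that add atoms: none
Why: Homogeneous hydrogenation with the rhodium phosphine catalyst saturates only the cis-disubstituted C2=C3 double bond and leaves the tetrasubstituted nitrile-conjugated C4=C5 bond, the benzylic acetal and C10 untouched.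

Step 5
Reactants: 11 (6S)-2,6-dimethyl-6-[(4R,5R)-4,5-diphenyl-1,3-dioxolan-2-yl]cyclohex-1-ene-1-carbonitrile; 12 (1E)-1-bromoprop-1-ene
Product: 14 (1S)-2-[(2E)-but-2-enoyl]-1,3-dimethylcyclohex-2-ene-1-carbaldehyde, via enone acetal 13 (not isolated)
Conditions: 12, Li, Et2O, 0 °C; then 11, −78 → 0 °C; then 3 M HCl, THF, 45 °C
Reagents that add atoms: water, O
Why: 1,2-Addition of (E)-prop-1-enyllithium to the hindered nitrile (the ketone synthesis used for damascones) gives a ketimine that aqueous acid hydrolyses to enone 13, and the same acid cleaves the dioxolane to the C9 aldehyde with release of the diol; the quaternary centre is untouched and any Z-enone isomerises to E in the acid.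

Step 6
Reactants: 14 (1S)-2-[(2E)-but-2-enoyl]-1,3-dimethylcyclohex-2-ene-1-carbaldehyde
Product: 15 (8aS)-2,5,8a-trimethyl-2,3,6,7,8,8a-hexahydronaphthalene-1,4-dione (C2 epimers)
Conditions: 2-(pentafluorophenyl)-6,7-dihydro-5H-pyrrolo[2,1-c][1,2,4]triazol-2-ium tetrafluoroborate (20 mol %), KN(SiMe3)2 (20 mol %), toluene, 70 °C
Reagents that add atoms: none
Why: Intramolecular Stetter reaction: the triazolylidene carbene turns the aldehyde into an acyl anion equivalent (Breslow intermediate) that adds in the 6-endo mode to the β-carbon of the butenoyl group and closes ring B as the 1,4-dione (C8–C9 bond); the new centre C8 (C2 of 15) is epimerisable, forms as a mixture and is settled in step 7.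

Step 7
Reactants: 15 (8aS)-2,5,8a-trimethyl-2,3,6,7,8,8a-hexahydronaphthalene-1,4-dione
Product: 17 (2R,4aS,8aS)-2,5,5,8a-tetramethyloctahydronaphthalene-1,4-dione, via silyl enol ether 16 (not isolated)
Conditions: Me2CuLi, TMSCl, THF, −78 → −20 °C; then 1 M HCl; then NaOMe (cat.), MeOH, rt
Reagents that add atoms: lithium dimethylcuprate, [Li+].C[Cu-]C
Why: Conjugate addition of the cuprate to the s-cis, pulegone-type enone, trapped as silyl enol ether 16, adds the second methyl at C4 (no stereocentre, two identical methyls); acid hydrolysis protonates C5 on the α-face, anti to the angular methyl, and NaOMe equilibration leaves the trans-fused dione with the C8 methyl equatorial (5S and 8R in labdane numbering, 4aS and 2R in 17).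

Step 8
Reactants: 17 (2R,4aS,8aS)-2,5,5,8a-tetramethyloctahydronaphthalene-1,4-dione
Product: 18 (2R,4R,4aS,8aS)-4-hydroxy-2,5,5,8a-tetramethyloctahydronaphthalen-1(2H)-one
Conditions: LiBH(s-Bu)3, THF, −78 °C; then H2O
Reagents that add atoms: none
Why: LiBH(s-Bu)3 is too bulky for the C9 carbonyl, which is flanked by the quaternary C10 and the C8 methine, and reduces the C6 carbonyl by equatorial attack from the α-face, away from the two syn-axial β-methyls, to give the axial 6β-alcohol (4R in 18).

Step 9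
Reactants: 18 (2R,4R,4aS,8aS)-4-hydroxy-2,5,5,8a-tetramethyloctahydronaphthalen-1(2H)-one
Product: 19 (1R,3R,4aS,8aS)-3,4a,8,8-tetramethyl-4-methylidenedecahydronaphthalen-1-ol
Conditions: Ph3PCH3Br, KOtBu, toluene, 90 °C
Reagents that add atoms: methyltriphenylphosphonium bromide, C[P+](c1ccccc1)(c1ccccc1)c1ccccc1.[Br-]
Why: Wittig methylenation of the hindered C9 ketone with excess ylide at elevated temperature gives the exocyclic alkene (C11); the hydroxyl is carried as its potassium alkoxide and the C8 methyl stays in its stable equatorial position.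

Step 10
Reactants: 19 (1R,3R,4aS,8aS)-3,4a,8,8-tetramethyl-4-methylidenedecahydronaphthalen-1-ol
Product: 20 (1R,2R,4R,4aS,8aS)-2,5,5,8a-tetramethyloctahydro-2H-spiro[naphthalene-1,2'-oxiran]-4-ol
Conditions: mCPBA, NaHCO3, CH2Cl2, 0 °C
Reagents that add atoms: mCPBA, O=C(OO)c1cccc(Cl)c1
Why: Prilezhaev epoxidation of the exocyclic 1,1-disubstituted alkene takes place on the α-face, anti to the adjacent axial C10 methyl, which puts the oxygen on C9 in the 9α configuration of the target.

Step 11
Reactants: 20 (1R,2R,4R,4aS,8aS)-2,5,5,8a-tetramethyloctahydro-2H-spiro[naphthalene-1,2'-oxiran]-4-ol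
Product: 21 (1R,2R,4R,4aS,8aS)-1-ethenyl-2,5,5,8a-tetramethyldecahydronaphthalene-1,4-diol
Conditions: Me3SI, n-BuLi, THF, −10 °C → rt
Reagents that add atoms: trimethylsulfonium iodide, C[S+](C)C.[I-]
Why: One-carbon homologation of a terminal epoxide to an allylic alcohol with excess dimethylsulfonium methylide (ylide opening at the CH2 terminus, then elimination of dimethyl sulfide) leaves the C9–O bond intact, so the 9α-hydroxyl is retained and the new vinyl group (C11, C12) is β.

Step 12
Reactants: 21 (1R,2R,4R,4aS,8aS)-1-ethenyl-2,5,5,8a-tetramethyldecahydronaphthalene-1,4-diol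
Product: 22 (1R,3R,4R,4aS,8aS)-4-ethenyl-4-hydroxy-3,4a,8,8-tetramethyldecahydronaphthalen-1-yl acetate
Conditions: Ac2O, DMAP, Et3N, CH2Cl2, rt → 40 °C
Reagents that add atoms: acetic anhydride, CC(=O)OC(C)=O
Why: DMAP-catalysed acylation esterifies the secondary 6β-hydroxyl, while the tertiary allylic 9-hydroxyl is too hindered to react; no stereocentre is touched.

Step 13
Reactants: 22 (1R,3R,4R,4aS,8aS)-4-ethenyl-4-hydroxy-3,4a,8,8-tetramethyldecahydronaphthalen-1-yl acetate; 23 4-bromo-1,5-dihydro-2H-pyrrol-2-one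
Product: 25 (1R,3R,4R,4aS,8aS)-4-hydroxy-3,4a,8,8-tetramethyl-4-[2-(5-oxo-2,5-dihydro-1H-pyrrol-3-yl)ethyl]decahydronaphthalen-1-yl acetate, via B-alkyl-9-BBN adduct 24 (not isolated)
Conditions: 9-BBN, THF, 0 → 50 °C; then 23, Pd(dppf)Cl2 (5 mol %), AsPh3, K3PO4, DMF–H2O, 50 °C
Reagents that add atoms: none
Why: Anti-Markovnikov hydroboration of the vinyl group followed by B-alkyl Suzuki–Miyaura coupling with the β-bromo unsaturated lactam forms the C12–C13 bond under mild base that spares the acetate; no stereocentre is touched.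

**Compound list**

1 | 1,1-dimethoxypropan-2-one | CC(=O)C(OC)OC | starting material
2 | (1R,2R)-1,2-diphenylethane-1,2-diol | O[C@H](c1ccccc1)[C@H](O)c1ccccc1 | starting material
3 | 1-[(4R,5R)-4,5-diphenyl-1,3-dioxolan-2-yl]ethan-1-one | CC(=O)C1O[C@H](c2ccccc2)[C@@H](c2ccccc2)O1 | intermediate
4 | diethyl [(E)-2-(cyclohexylamino)ethenyl]phosphonate | CCOP(=O)(OCC)/C=C/NC1CCCCC1 | starting material
5 | (2E)-N-cyclohexyl-3-[(4R,5R)-4,5-diphenyl-1,3-dioxolan-2-yl]but-2-en-1-imine | C1CCCCC1N=C/C=C(\C)C2O[C@H](c3ccccc3)[C@@H](c3ccccc3)O2 | intermediate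
6 | (2E)-3-[(4R,5R)-4,5-diphenyl-1,3-dioxolan-2-yl]but-2-enal | O=C/C=C(\C)C1O[C@H](c2ccccc2)[C@@H](c2ccccc2)O1 | intermediate
7 | diethyl [(2E)-3-cyano-2-methylprop-2-en-1-yl]phosphonate | N#C/C=C(\C)CP(=O)(OCC)OCC | starting material
8 | (2E,4E,6E)-7-[(4R,5R)-4,5-diphenyl-1,3-dioxolan-2-yl]-3-methylocta-2,4,6-trienenitrile (equilibrating with its double-bond isomers) | N#C/C=C(C)/C=C/C=C(\C)C1O[C@H](c2ccccc2)[C@@H](c2ccccc2)O1 | intermediate
9 | 2,6-dimethyl-6-[(4R,5R)-4,5-diphenyl-1,3-dioxolan-2-yl]cyclohexa-2,4-diene-1-carbonitrile (both configurations at C1 and C6) | N#CC1C(C)=CC=CC1(C)C1O[C@H](c2ccccc2)[C@@H](c2ccccc2)O1 | intermediate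
10 | (6S)-2,6-dimethyl-6-[(4R,5R)-4,5-diphenyl-1,3-dioxolan-2-yl]cyclohexa-1,3-diene-1-carbonitrile | N#CC1=C(C)C=CC[C@]1(C)C1O[C@H](c2ccccc2)[C@@H](c2ccccc2)O1 | intermediate
11 | (6S)-2,6-dimethyl-6-[(4R,5R)-4,5-diphenyl-1,3-dioxolan-2-yl]cyclohex-1-ene-1-carbonitrile | N#CC1=C(C)CCC[C@]1(C)C1O[C@H](c2ccccc2)[C@@H](c2ccccc2)O1 | intermediate
12 | (1E)-1-bromoprop-1-ene | C/C=C/Br | starting material
13 | (2E)-1-{(6S)-2,6-dimethyl-6-[(4R,5R)-4,5-diphenyl-1,3-dioxolan-2-yl]cyclohex-1-en-1-yl}but-2-en-1-one | C/C=C/C(=O)C1=C(C)CCC[C@]1(C)C1O[C@H](c2ccccc2)[C@@H](c2ccccc2)O1 | intermediate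
14 | (1S)-2-[(2E)-but-2-enoyl]-1,3-dimethylcyclohex-2-ene-1-carbaldehyde | C/C=C/C(=O)C1=C(C)CCC[C@]1(C)C=O | intermediate
15 | (8aS)-2,5,8a-trimethyl-2,3,6,7,8,8a-hexahydronaphthalene-1,4-dione (C2 epimers) | O=C1CC(C)C(=O)[C@@]2(C)CCCC(C)=C12 | intermediate
16 | (8aS)-2,5,5,8a-tetramethyl-4-[(trimethylsilyl)oxy]-3,5,6,7,8,8a-hexahydronaphthalen-1(2H)-one (C2 epimers) | C[Si](C)(C)OC1=C2C(C)(C)CCC[C@]2(C)C(=O)C(C)C1 | intermediate
17 | (2R,4aS,8aS)-2,5,5,8a-tetramethyloctahydronaphthalene-1,4-dione | O=C1C[C@@H](C)C(=O)[C@@]2(C)CCCC(C)(C)[C@H]12 | intermediate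
18 | (2R,4R,4aS,8aS)-4-hydroxy-2,5,5,8a-tetramethyloctahydronaphthalen-1(2H)-one | O[C@@H]1C[C@@H](C)C(=O)[C@@]2(C)CCCC(C)(C)[C@H]12 | intermediate
19 | (1R,3R,4aS,8aS)-3,4a,8,8-tetramethyl-4-methylidenedecahydronaphthalen-1-ol | O[C@@H]1C[C@@H](C)C(=C)[C@@]2(C)CCCC(C)(C)[C@H]12 | intermediate
20 | (1R,2R,4R,4aS,8aS)-2,5,5,8a-tetramethyloctahydro-2H-spiro[naphthalene-1,2'-oxiran]-4-ol (epoxide oxygen anti to the angular methyl) | O[C@@H]1C[C@@H](C)[C@]3(CO3)[C@@]2(C)CCCC(C)(C)[C@H]12 | intermediate
21 | (1R,2R,4R,4aS,8aS)-1-ethenyl-2,5,5,8a-tetramethyldecahydronaphthalene-1,4-diol | O[C@@H]1C[C@@H](C)[C@](O)(C=C)[C@@]2(C)CCCC(C)(C)[C@H]12 | intermediate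
22 | (1R,3R,4R,4aS,8aS)-4-ethenyl-4-hydroxy-3,4a,8,8-tetramethyldecahydronaphthalen-1-yl acetate | CC(=O)O[C@@H]1C[C@@H](C)[C@](O)(C=C)[C@@]2(C)CCCC(C)(C)[C@H]12 | intermediate
23 | 4-bromo-1,5-dihydro-2H-pyrrol-2-one | O=C1C=C(Br)CN1 | starting material
24 | (1R,3R,4R,4aS,8aS)-4-[2-(9-borabicyclo[3.3.1]nonan-9-yl)ethyl]-4-hydroxy-3,4a,8,8-tetramethyldecahydronaphthalen-1-yl acetate | CC(=O)O[C@@H]1C[C@@H](C)[C@](O)(CCB3C4CCCC3CCC4)[C@@]2(C)CCCC(C)(C)[C@H]12 | intermediate
25 | (1R,3R,4R,4aS,8aS)-4-hydroxy-3,4a,8,8-tetramethyl-4-[2-(5-oxo-2,5-dihydro-1H-pyrrol-3-yl)ethyl]decahydronaphthalen-1-yl acetate | CC(=O)O[C@@H]1C[C@@H](C)[C@](O)(CCC2=CC(=O)NC2)[C@@]2(C)CCCC(C)(C)[C@H]12 | target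

**Step count.** Total: 13 steps. Longest linear sequence: 13 steps (1 to 25).

**Steps most likely to fail**

Step 3. The E-to-Z equilibration of the central double bond may be too slow compared with thermal decomposition of the polyene nitrile, so that ring closure stalls; the separation of the C10 epimers may also be inefficient. The fallback sets out from 6 and inverts the roles of the two C5 units so that the cis-triene is made directly. Luche reduction (NaBH4, CeCl3, MeOH) gives (2E)-3-[(4R,5R)-4,5-diphenyl-1,3-dioxolan-2-yl]but-2-en-1-ol F1. CBr4/PPh3 converts it into (4R,5R)-2-[(2E)-4-bromobut-2-en-2-yl]-4,5-diphenyl-1,3-dioxolane F2, and PPh3 in toluene gives {(2E)-3-[(4R,5R)-4,5-diphenyl-1,3-dioxolan-2-yl]but-2-en-1-yl}triphenylphosphonium bromide F3. SeO2 oxidation of commercial 3-methylbut-2-enenitrile gives (2E)-3-methyl-4-oxobut-2-enenitrile F4. Wittig reaction of the allylic ylide of F3 (NaN(SiMe3)2, THF, −78 °C) with F4, which is not E-selective, gives directly a large share of (2E,4Z,6E)-7-[(4R,5R)-4,5-diphenyl-1,3-dioxolan-2-yl]-3-methylocta-2,4,6-trienenitrile F5. This isomer closes at 80–110 °C without iodine to 9 and is isomerised with DBU and separated as before; the route is rejoined at 10.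

Step 6. The carbene may fail to add to the α-quaternary aldehyde, so that no acyl anion equivalent forms and base-induced deformylation takes over. The fallback sets out from 14. SmI2 (THF, MeOH, −78 °C) brings about a reductive ketyl–enone cyclisation between the aldehyde carbon and the β-carbon of the butenoyl group to give (4aS)-4-hydroxy-3,4a,8-trimethyl-3,4,4a,5,6,7-hexahydronaphthalen-1(2H)-one F6. Oxidation with Dess–Martin periodinane then gives the dione; the route is rejoined at 15.

Step 7. Methyl transfer to the fully substituted β-carbon next to the quaternary centre may be too slow, so that the enone is recovered or merely reduced. The fallback sets out from 15. Methylene transfer with dimethylsulfoxonium methylide (Me3S(O)I, NaH, DMSO, 50 °C) to the enone double bond, on the face anti to the angular methyl, gives (8aS)-2,5,8a-trimethyl-4a,5-methanooctahydronaphthalene-1,4-dione F7. Reductive cleavage of this cyclopropyl ketone (SmI2, HMPA, t-BuOH) breaks the cyclopropane bond that is axial to ring B, the one to the new CH2, which becomes the second C4 methyl. The resulting enolate is protonated and equilibrated with NaOMe as in step 7; the route is rejoined at 17.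

**Further compounds**

F1 | step 3 | (2E)-3-[(4R,5R)-4,5-diphenyl-1,3-dioxolan-2-yl]but-2-en-1-ol | OC/C=C(\C)C1O[C@H](c2ccccc2)[C@@H](c2ccccc2)O1
F2 | step 3 | (4R,5R)-2-[(2E)-4-bromobut-2-en-2-yl]-4,5-diphenyl-1,3-dioxolane | BrC/C=C(\C)C1O[C@H](c2ccccc2)[C@@H](c2ccccc2)O1
F3 | step 3 | {(2E)-3-[(4R,5R)-4,5-diphenyl-1,3-dioxolan-2-yl]but-2-en-1-yl}triphenylphosphonium bromide | [Br-].c1ccccc1[P+](c1ccccc1)(c1ccccc1)C/C=C(\C)C1O[C@H](c2ccccc2)[C@@H](c2ccccc2)O1
F4 | step 3 | (2E)-3-methyl-4-oxobut-2-enenitrile | N#C/C=C(\C)C=O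
F5 | step 3 | (2E,4Z,6E)-7-[(4R,5R)-4,5-diphenyl-1,3-dioxolan-2-yl]-3-methylocta-2,4,6-trienenitrile | N#C/C=C(C)/C=C\C=C(/C)C1O[C@H](c2ccccc2)[C@@H](c2ccccc2)O1
F6 | step 6 | (4aS)-4-hydroxy-3,4a,8-trimethyl-3,4,4a,5,6,7-hexahydronaphthalen-1(2H)-one (C3/C4 epimers) | O=C1CC(C)C(O)[C@@]2(C)CCCC(C)=C12
F7 | step 7 | (8aS)-2,5,8a-trimethyl-4a,5-methanooctahydronaphthalene-1,4-dione (methylene bridge anti to the 8a-methyl) | O=C1CC(C)C(=O)[C@@]2(C)CCC[C@@]3(C)C[C@@]123
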